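- Late in the summer flask product hardly moves: 53.0% at 15.0 min, 54.3% at 20.0 min, with electrophile still at 46.3%.

- summer: electrophile 0.50 M; nucleophile 0.55 M; free base 0.60 M; protic impurity 0.050 M; temperature 25 °C; the very flask that is asked about, followed so far
- flask: electrophile 0.50 M; nucleophile 0.550 M; free base 0.600 M; protic impurity 0.0500 M; temperature 25 °C; time 25 min

- summer (time / min: product / %, electrophile / %): 2.00: 22.5, 76.6; 5.00: 38.2, 62.9; 10.0: 48.2, 52.4; 15.0: 53.0, 48.8; 20.0: 54.3, 46.3

(readings scatter by 1 percentage point)

- delta: at 25 min raise the temperature by 20 K, then wait 8.0 min
- zeta: at 25 min take out 90% of the product then present, then wait 8.0 min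
- gamma: at 25 min add free base, 100% of the amount charged, then wait 8.0 min
- epsilon: at 25 min add nucleophile, 50.0% of the amount charged, then wait 8.0 min
- beta: change nothing and wait 8.0 min more

- product taken out counts as made
- what was read earlier has a scatter of 1 percentage point, one standard deviation
- additions bring no volume worth counting
- the earlier runs do not show what temperature does; that part of a forecast is a guess

1. product, in percent of the electrophile first charged, at 25 min
2. the option that brings most further product ("none" if no option brings more than 2 percentage points) (delta / zeta / gamma / epsilon / beta / none)
3. product present, with what was taken out counted in, in percent of the electrophile first charged, after epsilon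
4. product present, with what was taken out counted in, in percent of the electrophile first charged, after beta

- Take the main step first, electrophile plus nucleophile giving product one for one. The first reading gives a rate constant of 0.290 /M/min, a time of 6.26 min at the charged nucleophile. By itself, counted with equal charges, that step puts the summer flask at 78.4% at 25 min, above what is read.
- Now let each product cost more nucleophile than the one it contains. The stall reads as 2.03 nucleophile per product; this is the nucleophile price, the nucleophile lost from the flask for each product made. Charged nucleophile divided by the price, over charged electrophile, gives a ceiling on product.
- As a check from a different reading, the first-reading constant at this price gives 46.8% at 10.0 min, against 48.2% read.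
- What remains is a creep of 1.3 percentage points in 5.00 min, against a scatter of 1 point in each reading. Extended, it gives this reckoning 55.6% at 25 min and 57.7% after waiting.
- Taking out product returns no nucleophile under this reckoning, but adding nucleophile lifts the ceiling to 81.5%. With electrophile held at its last reading, 66.4% of the addition is spent in 8.0 min, giving 73.6%, on the high side. This reckoning commits to epsilon.
- The forecast, holding that “this looks like an approach to equilibrium”, gives 55.3% now, 55.8% after waiting and 66.5% after epsilon, and chooses zeta, which differs from the choice above.
- The flask gives 56.3% at 25 min, and epsilon is best with 17 points, reaching 73.0%, below the ceiling of 81.5%. Taking out product brings 2.2 points, the same as waiting with 2.2 points, which ends at 58.5%.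

    protic impurity + free base → quenched reagent (k = 14.2 /M/min, Ea = 59.0 kJ/mol)
    acid set free + free base ⇌ salt of the base (K = 13400 /M, k = 0.446 /M/min, Ea = 74.0 kJ/mol, ΔH = −37.0 kJ/mol)
    nucleophile + acid set free ⇌ protonated nucleophile, settled at all times (K = 1670 /M, ΔH = 17.0 kJ/mol)
    electrophile + nucleophile → acid set free + product (k = 0.315 /M/min, Ea = 46.0 kJ/mol)
    acid set free → by-product carried off (k = 0.119 /min, Ea = 77.0 kJ/mol)
    (constants at 25 °C)

- By 5.00 min the main step in the flask had done 68% of its turnover up to 25 min, and by 12.5 min protonated nucleophile stood at 0.245 M with nucleophile at 9.30% of its charge. Protonated nucleophile still stood at 0.247 M at 25.0 min, while salt of the base went from 0.00338 M to 0.0189 M, that step having 18% of its turnover behind it at 12.5 min.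
- In the neighbour with 1.4 M of nucleophile the price puts the ceiling at 138%, above the whole charge, so electrophile is the limiting reagent, and spending it completely leaves 27.7% of the nucleophile. That flask gives 98.8% product with 30% of its nucleophile left at 25.0 min.

The earlier runs and the new flask come from a simulation with constants of no real substance, and the scatter is random.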